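(The numbers in the tables are calculated for an exercise; noise was put on by code.)

36.8% of the J charged is the number to hold this flask against.

| flask | J | L | remark | time |
|---|---|---|---|---|
| summer | 3 M | 200 mM (held) | the very flask that is asked about, followed so far |  |
| spring | 1.5 M | 200 mM (held) | run made earlier |  |
| flask | 3.0 M | 200 mM (held) |  | 2.5 d |

| run | time / h | G / % | J / % |
|---|---|---|---|
| summer | 0.250 | 16.0 | 74.8 |
| summer | 1.00 | 23.4 | 19.3 |
| summer | 5.00 | 0.3 | 0.3 |
| summer | 25.0 | 0.4 | 0.2 |
| spring | 0.417 | 30.1 | 48.4 |
| spring | 2.00 | 3.8 | 1.0 |
| spring | 10.0 | 0.7 | 0 |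
| spring | 40.0 | 0.5 | 0.1 |

(scatter of a reading: 0.3 percentage points)

- at the start none of L is in solution

* the best time, 2.5 d at the latest, for G
* the amount of G, in percent of the J charged, at that time

Suppose J and G are each lost in proportion to one concentration, dissolved L, with equal constants (pseudo-first-order at each moment). Time then drops out of the summer flask. Take J as a fraction of the charge and use its own clock:

θ = −ln J, G = w·θ·J

A chain in which every J becomes G has w = 1 and peaks at θ = 1, with J and G both at 36.8%. That is my bound from above, under this supposition. The bound from below is the summer reading 23.4%, within its scatter.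

Now tighten it from the summer readings:

w = 0.737 at 0.250 h, w = 0.737 at 1.00 h

This w, G over what such a chain holds at that J, is the keep factor, here as read from the summer readings. The spring reading at 0.417 h gives 0.857.

Under the same supposition, my upper figure for the summer peak is w/e:

27.1% of the charge

For the time, J crosses 36.8% between the two readings, and log interpolation puts that at 0.643 h.

The forecast, holding that “the best time falls early”, gives 27% at 0.62 h, inside the bracket on amount and earlier than my time.

The flask gives 25.0% at 0.734 h, with J at 33.6% of the charge and D, each D counted as two, at 26.6%.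

    Z + G → X (k = 0.260 L mol⁻¹ min⁻¹)
    J + G → D (k = 0.0100 L mol⁻¹ min⁻¹)
    J + Z → G (k = 0.280 L mol⁻¹ min⁻¹)
    L ⇌ Z, rate k4*(csat - [Z]) (kL = 0.370 min⁻¹)

Z, the dissolved L, takes G and J at constants in the ratio 0.929. At the flask's peak, w comes to 0.682. For the neighbour flask with 1.8 M of J, reading w across by charge between spring and summer gives 0.833, so w/e is 30.6% of the charge, and that flask gives 30.5%.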